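**Plan**
- Numbering: oxolane ring O–C7'–C8'–C8–C9; C7 is the carbinol carbon on C8 (ring A); C9' is the CH2OH carbon on C8'; ring B sits on C7'.
- Retrosynthesis: after unmasking (phenol pivalates, C7 silyl ether, C9' CH2OH ⇐ CO2H ⇐ CH2NO2, ring C9H2 ⇐ lactol), the lactol is cut at C8–C8' and at O7'–C9 into β-silyloxy aldehyde 8 (C7–C8–C9) and γ-hydroxy nitroalkene 14 (C7'–C8'–C9').
- Enabling feature: C8 is α to aldehyde-level C9, C8' is β to nitro-masked C9', and O7' can reach C9 through C7'–C8'–C8, so a syn aldehyde–nitroalkene Michael addition maps onto the cis C7/C9' pair and the hydroxyl closes the oxolane.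
- Forward: vanillin pivalate 2 feeds both halves (three steps to 8, five to 14); step 10 joins them and forms the only ring; four steps adjust oxidation level and remove protection.
- Stereochemistry: C7 from Brown allylboration, C7' from lipase resolution, C8 and C8' from the (S)-diarylprolinol silyl ether (syn Michael addition).

Key step: step 10

Remark: ArP = 3-methoxy-4-(pivaloyloxy)phenyl; TBS = tert-butyldimethylsilyl.
Assumption: both phenols are carried as pivalates and the C7 hydroxyl as its TBS ether; the electron-poor rings are chosen to disfavour benzylic ionisation (loss of the C7 silyloxy group from the enamine, Lewis-acid opening at C7').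

Step 1
Reactants: 1 vanillin
Product: 2 4-formyl-2-methoxyphenyl pivalate
Conditions: PivCl, Et3N, DMAP (cat.), CH2Cl2, 0 °C → rt
Reagents that add atoms: pivaloyl chloride, CC(C)(C)C(Cl)=O
Why: DMAP-catalysed O-acylation of the phenol gives a hindered aryl ester that should survive every step up to the hydride reduction and makes both aryl rings poorer donors.

Step 2
Reactants: 2 4-formyl-2-methoxyphenyl pivalate; 3 (+)-B-allyldiisopinocampheylborane
Product: 5 4-[(1R)-1-hydroxybut-3-en-1-yl]-2-methoxyphenyl pivalate, via borinate ester 4 (not isolated)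
Conditions: Et2O, −78 °C; then 3 M aq. NaOAc, 30% H2O2, 0 °C → rt
Reagents that add atoms: (+)-B-allyldiisopinocampheylborane (3), C=CCB([C@H]1C[C@H]2C[C@@H]([C@@H]1C)C2(C)C)[C@H]1C[C@H]2C[C@@H]([C@@H]1C)C2(C)C
Why: Brown allylboration through a chair transition state, in which the (−)-α-pinene-derived reagent delivers allyl to the aldehyde face that gives the (R)-carbinol (its enantiomer gives (S)-1-phenylbut-3-en-1-ol from benzaldehyde), sets C7, and the buffered peroxide work-up should spare the aryl pivalate.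

Step 3
Reactants: 5 4-[(1R)-1-hydroxybut-3-en-1-yl]-2-methoxyphenyl pivalate
Product: 6 4-[(1R)-1-(TBSO)but-3-en-1-yl]-2-methoxyphenyl pivalate
Conditions: TBSOTf, 2,6-lutidine, CH2Cl2, −78 → 0 °C
Reagents that add atoms: tert-butyldimethylsilyl triflate, CC(C)(C)[Si](C)(C)OS(=O)(=O)C(F)(F)F
Why: Silylation of the secondary alcohol with a silyl triflate and a hindered base installs a poor leaving group at C7 that tolerates the later amine, Lewis acid, nitrite and hydride steps.

Step 4
Reactants: 6 4-[(1R)-1-(TBSO)but-3-en-1-yl]-2-methoxyphenyl pivalate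
Product: 8 4-[(1R)-1-(TBSO)-3-oxopropyl]-2-methoxyphenyl pivalate, via ozonide 7 (not isolated)
Conditions: O3, CH2Cl2, −78 °C; then PPh3, −78 °C → rt
Reagents that add atoms: ozone, [O-][O+]=O
Why: Ozonolysis with reductive work-up cleaves the terminal alkene to the aldehyde faster than ozone attacks the acyloxy-deactivated arene and leaves C7 untouched.

Step 5
Reactants: 2 4-formyl-2-methoxyphenyl pivalate; 9 vinylmagnesium bromide
Product: 10 rac-4-(1-hydroxyprop-2-en-1-yl)-2-methoxyphenyl pivalate
Conditions: CH2=CHMgBr, THF, −78 °C; then sat. aq. NH4Cl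
Reagents that add atoms: vinylmagnesium bromide (9), C=C[Mg]Br
Why: Grignard 1,2-addition to the aldehyde, which at −78 °C is far more electrophilic than the hindered aryl pivalate, gives the racemic allylic alcohol.

Step 6
Reactants: 10 rac-4-(1-hydroxyprop-2-en-1-yl)-2-methoxyphenyl pivalate
Product: 11 4-[(1S)-1-hydroxyprop-2-en-1-yl]-2-methoxyphenyl pivalate
Conditions: Novozym 435 (immobilised lipase B of Candida antarctica), vinyl acetate, tBuOMe, 30 °C, stopped just past half conversion; chromatography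
Reagents that add atoms: none
Why: Enzymatic kinetic resolution by lipase-catalysed transesterification acylates the (R)-alcohol (aryl as the large, vinyl as the medium group), so the (S)-alcohol carrying the C7' configuration should remain and is separated from the (R)-acetate.

Step 7
Reactants: 11 4-[(1S)-1-hydroxyprop-2-en-1-yl]-2-methoxyphenyl pivalate
Product: 12 4-[(1S)-1-(TBSO)prop-2-en-1-yl]-2-methoxyphenyl pivalate
Conditions: TBSCl, imidazole, DMF, 0 °C → rt
Reagents that add atoms: tert-butyldimethylsilyl chloride, CC(C)(C)[Si](C)(C)Cl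
Why: Silylation masks the benzylic allylic carbinol so that the nitroxyl/NO2 medium of the next step cannot oxidise it to the ketone.

Step 8
Reactants: 12 4-[(1S)-1-(TBSO)prop-2-en-1-yl]-2-methoxyphenyl pivalate
Product: 13 4-[(1S,2E)-1-(TBSO)-3-nitroprop-2-en-1-yl]-2-methoxyphenyl pivalate
Conditions: AgNO2 (3 equiv), TEMPO (0.4 equiv), 4 Å molecular sieves, ClCH2CH2Cl, 70 °C
Reagents that add atoms: AgNO2, [Ag+].[O-]N=O
Why: Radical nitration of a terminal alkene, in which NO2 from AgNO2 adds to the terminal carbon and TEMPO-mediated hydrogen abstraction restores the double bond, should give the (E)-nitroalkene without touching C7'.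

Step 9
Reactants: 13 4-[(1S,2E)-1-(TBSO)-3-nitroprop-2-en-1-yl]-2-methoxyphenyl pivalate
Product: 14 4-[(1S,2E)-1-hydroxy-3-nitroprop-2-en-1-yl]-2-methoxyphenyl pivalate
Conditions: 48% aq. HF, MeCN, 0 °C → rt
Reagents that add atoms: none
Why: Acidic fluoride desilylation cleaves the alkyl silyl ether while the acid-tolerant nitroalkene and aryl pivalate survive, and the electron-poor nitrovinyl group prevents ionisation at C7'.

Step 10
Reactants: 8 4-[(1R)-1-(TBSO)-3-oxopropyl]-2-methoxyphenyl pivalate; 14 4-[(1S,2E)-1-hydroxy-3-nitroprop-2-en-1-yl]-2-methoxyphenyl pivalate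
Product: 17 (3S,4R,5S)-5-ArP-3-[(R)-ArP(TBSO)methyl]-4-(nitromethyl)oxolan-2-ol (anomeric mixture), via enamine 15 (not isolated), via open-chain nitro aldehyde 16 (not isolated)
Conditions: (S)-2-[diphenyl(trimethylsilyloxy)methyl]pyrrolidine (10 mol%), 4-nitrophenol (10 mol%), toluene, 0 °C → rt; 8 in 1.5-fold excess
Reagents that add atoms: none
Why: The amine condenses with 8 to the E-enamine 15, whose C8 adds to C8' of 14 through the synclinal open transition state; hydrolysis frees the catalyst and nitro aldehyde 16, whose C7' hydroxyl adds to the C9 carbonyl, so C8–C8' and O7'–C9 form in one operation. The closest known reactions are the diarylprolinol silyl ether-catalysed syn-selective Michael addition of aldehydes to nitroalkenes and the Michael–hemiacetalization cascades of hydroxy nitroalkenes. The oxolane ring (O7'–C7'–C8'–C8–C9) closes 5-exo-trig by hemiacetalization, and the anomeric centre is left as a mixture that step 11 removes. C8 is set by the catalyst, whose diphenyl(silyloxy)methyl group shields one enamine face so that the (S)-amine gives the sense known for (2R,3S)-2-methyl-4-nitro-3-phenylbutanal from propanal and β-nitrostyrene (the C7 group takes the place of methyl, the C7' group that of phenyl), and C8' is set by the syn topology of the transition state, which places C7 and C9' cis on the ring. The step needs catalyst control over the two preset centres and an enamine that does not expel silanolate: attack anti to the C7–OSi bond gives the required 7,8-anti arrangement and should reinforce the catalyst, the small free C7' carbinol lies outside the transition-state core, and the pivalate-deactivated ring A, the poor silyloxy leaving group and the weakly acidic co-catalyst disfavour β-elimination.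

Step 11
Reactants: 17 (3S,4R,5S)-5-ArP-3-[(R)-ArP(TBSO)methyl]-4-(nitromethyl)oxolan-2-ol
Product: 18 (2S,3R,4R)-2-ArP-4-[(R)-ArP(TBSO)methyl]-3-(nitromethyl)oxolane
Conditions: Et3SiH, BF3·OEt2, CH2Cl2, −78 → −40 °C
Reagents that add atoms: none
Why: Ionic hydrogenation (reductive deoxygenation) of the lactol at its anomeric carbon by Et3SiH under BF3 activation should leave the C7 silyl ether and the C7'–O bond intact at low temperature because both are benzylic to acyloxy-deactivated rings.

Step 12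
Reactants: 18 (2S,3R,4R)-2-ArP-4-[(R)-ArP(TBSO)methyl]-3-(nitromethyl)oxolane
Product: 19 (2S,3S,4R)-2-ArP-4-[(R)-ArP(TBSO)methyl]oxolane-3-carboxylic acid
Conditions: NaNO2, AcOH, DMSO, 35 °C
Reagents that add atoms: NaNO2, [Na+].[O-]N=O; water, O (sources of the two carboxyl oxygens)
Why: Nef-type nitrosative oxidation of a primary nitroalkane to the carboxylic acid avoids a free C9' aldehyde, so the C8' configuration should be kept and β-elimination of the ring oxygen avoided.

Step 13
Reactants: 19 (2S,3S,4R)-2-ArP-4-[(R)-ArP(TBSO)methyl]oxolane-3-carboxylic acid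
Product: 20 4-[(2S,3R,4R)-4-[(R)-(TBSO)(4-hydroxy-3-methoxyphenyl)methyl]-3-(hydroxymethyl)oxolan-2-yl]-2-methoxyphenol
Conditions: LiAlH4, THF, 0 °C → rt; aq. KNaC4H4O6 work-up
Reagents that add atoms: none
Why: Hydride reduction with LiAlH4 converts the carboxylic acid into the C9' primary alcohol and cleaves both aryl pivalates in the same operation, while the silyl ether and the oxolane are inert.

Step 14
Reactants: 20 4-[(2S,3R,4R)-4-[(R)-(TBSO)(4-hydroxy-3-methoxyphenyl)methyl]-3-(hydroxymethyl)oxolan-2-yl]-2-methoxyphenol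
Product: 21 target
Conditions: Bu4NF, AcOH (1:1), THF, 0 °C → rt
Reagents that add atoms: none
Why: Fluoride-mediated desilylation frees the C7 hydroxyl, and buffering with acetic acid keeps the phenols protonated so that no quinone methide should form from the 4-hydroxybenzylic carbinol.

**Compound list**
1 | vanillin (4-hydroxy-3-methoxybenzaldehyde) | COc1cc(C=O)ccc1O | starting material
2 | 4-formyl-2-methoxyphenyl pivalate | COc1cc(C=O)ccc1OC(=O)C(C)(C)C | intermediate
3 | (+)-B-allyldiisopinocampheylborane, (+)-Ipc2B(allyl), derived from (−)-α-pinene | C=CCB([C@H]1C[C@H]2C[C@@H]([C@@H]1C)C2(C)C)[C@H]1C[C@H]2C[C@@H]([C@@H]1C)C2(C)C | starting material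
4 | diisopinocampheylborinate ester of (R)-alcohol 5 | C=CC[C@@H](OB([C@H]1C[C@H]2C[C@@H]([C@@H]1C)C2(C)C)[C@H]1C[C@H]2C[C@@H]([C@@H]1C)C2(C)C)c1ccc(OC(=O)C(C)(C)C)c(OC)c1 | intermediate (not isolated)
5 | 4-[(1R)-1-hydroxybut-3-en-1-yl]-2-methoxyphenyl pivalate | C=CC[C@@H](O)c1ccc(OC(=O)C(C)(C)C)c(OC)c1 | intermediate
6 | 4-[(1R)-1-(tert-butyldimethylsilyloxy)but-3-en-1-yl]-2-methoxyphenyl pivalate | C=CC[C@@H](O[Si](C)(C)C(C)(C)C)c1ccc(OC(=O)C(C)(C)C)c(OC)c1 | intermediate
7 | ozonide of 6, 4-[(1R)-1-(tert-butyldimethylsilyloxy)-2-(1,2,4-trioxolan-3-yl)ethyl]-2-methoxyphenyl pivalate (mixture at the trioxolane carbon) | C1OC(C[C@@H](O[Si](C)(C)C(C)(C)C)c2ccc(OC(=O)C(C)(C)C)c(OC)c2)OO1 | intermediate (not isolated)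
8 | 4-[(1R)-1-(tert-butyldimethylsilyloxy)-3-oxopropyl]-2-methoxyphenyl pivalate | O=CC[C@@H](O[Si](C)(C)C(C)(C)C)c1ccc(OC(=O)C(C)(C)C)c(OC)c1 | intermediate
9 | vinylmagnesium bromide, CH2=CHMgBr | C=C[Mg]Br | starting material
10 | rac-4-(1-hydroxyprop-2-en-1-yl)-2-methoxyphenyl pivalate | COc1cc(C(O)C=C)ccc1OC(=O)C(C)(C)C | intermediate
11 | 4-[(1S)-1-hydroxyprop-2-en-1-yl]-2-methoxyphenyl pivalate | COc1cc([C@@H](O)C=C)ccc1OC(=O)C(C)(C)C | intermediate
12 | 4-[(1S)-1-(tert-butyldimethylsilyloxy)prop-2-en-1-yl]-2-methoxyphenyl pivalate | COc1cc([C@@H](O[Si](C)(C)C(C)(C)C)C=C)ccc1OC(=O)C(C)(C)C | intermediate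
13 | 4-[(1S,2E)-1-(tert-butyldimethylsilyloxy)-3-nitroprop-2-en-1-yl]-2-methoxyphenyl pivalate | COc1cc([C@@H](O[Si](C)(C)C(C)(C)C)/C=C/[N+](=O)[O-])ccc1OC(=O)C(C)(C)C | intermediate
14 | 4-[(1S,2E)-1-hydroxy-3-nitroprop-2-en-1-yl]-2-methoxyphenyl pivalate | COc1cc([C@@H](O)/C=C/[N+](=O)[O-])ccc1OC(=O)C(C)(C)C | intermediate
15 | E-enamine of 8, 4-[(1R,2E)-1-(tert-butyldimethylsilyloxy)-3-{(2S)-2-[diphenyl(trimethylsilyloxy)methyl]pyrrolidin-1-yl}prop-2-en-1-yl]-2-methoxyphenyl pivalate | CC(C)(C)[Si](C)(C)O[C@H](/C=C/N1CCC[C@H]1C(O[Si](C)(C)C)(c1ccccc1)c1ccccc1)c1ccc(OC(=O)C(C)(C)C)c(OC)c1 | intermediate (not isolated)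
16 | (2S,3R)-2-[(R)-ArP(tert-butyldimethylsilyloxy)methyl]-3-[(S)-ArP(hydroxy)methyl]-4-nitrobutanal | O=C[C@H]([C@@H](O[Si](C)(C)C(C)(C)C)c1ccc(OC(=O)C(C)(C)C)c(OC)c1)[C@@H]([C@H](O)c1ccc(OC(=O)C(C)(C)C)c(OC)c1)C[N+](=O)[O-] | intermediate (not isolated)
17 | (3S,4R,5S)-5-ArP-3-[(R)-ArP(tert-butyldimethylsilyloxy)methyl]-4-(nitromethyl)oxolan-2-ol, anomeric mixture | COc1cc([C@H]2OC(O)[C@H]([C@@H](O[Si](C)(C)C(C)(C)C)c3ccc(OC(=O)C(C)(C)C)c(OC)c3)[C@@H]2C[N+](=O)[O-])ccc1OC(=O)C(C)(C)C | intermediate
18 | (2S,3R,4R)-2-ArP-4-[(R)-ArP(tert-butyldimethylsilyloxy)methyl]-3-(nitromethyl)oxolane | COc1cc([C@H]2OC[C@H]([C@@H](O[Si](C)(C)C(C)(C)C)c3ccc(OC(=O)C(C)(C)C)c(OC)c3)[C@@H]2C[N+](=O)[O-])ccc1OC(=O)C(C)(C)C | intermediate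
19 | (2S,3S,4R)-2-ArP-4-[(R)-ArP(tert-butyldimethylsilyloxy)methyl]oxolane-3-carboxylic acid | COc1cc([C@H]2OC[C@H]([C@@H](O[Si](C)(C)C(C)(C)C)c3ccc(OC(=O)C(C)(C)C)c(OC)c3)[C@@H]2C(=O)O)ccc1OC(=O)C(C)(C)C | intermediate
20 | 4-[(2S,3R,4R)-4-[(R)-(tert-butyldimethylsilyloxy)(4-hydroxy-3-methoxyphenyl)methyl]-3-(hydroxymethyl)oxolan-2-yl]-2-methoxyphenol | COc1cc([C@H]2OC[C@H]([C@@H](O[Si](C)(C)C(C)(C)C)c3ccc(O)c(OC)c3)[C@@H]2CO)ccc1O | intermediate
21 | 4-[(2S,3R,4R)-4-[(R)-hydroxy(4-hydroxy-3-methoxyphenyl)methyl]-3-(hydroxymethyl)oxolan-2-yl]-2-methoxyphenol | COc1cc([C@H]2OC[C@H]([C@@H](O)c3ccc(O)c(OC)c3)[C@@H]2CO)ccc1O | target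

**Step count and risks**

Total: 14 steps. Longest linear sequence: 11 steps (steps 1, 5, 6, 7, 8, 9, 10, 11, 12, 13, 14).

Step 10 is the most likely to fail. Enamine 15 may lose silanolate to give the cinnamaldehyde-type iminium ion. C–C bond formation between two branched partners may be slow enough that the unprotected hydroxy nitroalkene is consumed by γ-deprotonation or by hemiacetal/oxa-Michael trapping with 8. Facial selectivity may erode if the free C7' carbinol opposes the catalyst. The fallback separates C–C bond formation from ring closure on a protected acceptor and sets out from 14 and 8. TESOTf and 2,6-lutidine (CH2Cl2, −78 °C) convert 14 into 4-[(1S,2E)-3-nitro-1-(triethylsilyloxy)prop-2-en-1-yl]-2-methoxyphenyl pivalate F1, a γ-silyloxy nitroalkene that cannot enter hemiacetal or oxa-Michael side reactions. Michael addition of 8 under the same amine should give the open-chain (2S,3R)-nitro aldehyde F2, which is isolated. AcOH/THF/H2O then removes only the triethylsilyl group, and the freed C7' hydroxyl closes onto C9, which returns to the route at lactol 17.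

Step 8 is the second risk. The radical nitration may stall or be diverted by hydrogen abstraction at the benzylic, allylic C7'–H, by acid-promoted loss of the silyl group, or by erosion of the E geometry. The fallback is a nitroaldol route from 12. Ozonolysis (O3, CH2Cl2, −78 °C; PPh3) should lead through the ozonide F3 to 4-[(1R)-1-(tert-butyldimethylsilyloxy)-2-oxoethyl]-2-methoxyphenyl pivalate F4, which is kept cold and not chromatographed because its α-aryl centre is configurationally labile. A Henry reaction with MeNO2 (catalytic iPr2NEt, 0 °C) should give the nitro alcohol F5 as a mixture at the new carbinol. Dehydration with MsCl/Et3N (−20 °C) returns to the route at 13.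

Step 11 is the third risk. Lewis-acid ionisation may not stay at the anomeric carbon: the benzylic C7'–O bond may open (epimerisation at C7' or over-reduction), the C7 silyloxy group may be lost, or the cationic intermediate may lose a proton to a 2,3-dihydrofuran and scramble C8. The fallback sets out from 17 and closes the ring by substitution instead. NaBH4 (MeOH/THF, 0 °C) should reduce the open-chain form of 17 to the 1,4-diol F6. TsCl in pyridine should sulfonylate the primary hydroxyl selectively to the tosylate F7. On warming, the C7' hydroxyl displaces the tosylate at C9 (5-exo-tet, C7' untouched), which returns to the route at 18.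

**Further compounds**
F1 | step 10 | 4-[(1S,2E)-3-nitro-1-(triethylsilyloxy)prop-2-en-1-yl]-2-methoxyphenyl pivalate | COc1cc([C@@H](O[Si](CC)(CC)CC)/C=C/[N+](=O)[O-])ccc1OC(=O)C(C)(C)C
F2 | step 10 | (2S,3R)-2-[(R)-ArP(tert-butyldimethylsilyloxy)methyl]-3-[(S)-ArP(triethylsilyloxy)methyl]-4-nitrobutanal | O=C[C@H]([C@@H](O[Si](C)(C)C(C)(C)C)c1ccc(OC(=O)C(C)(C)C)c(OC)c1)[C@@H]([C@H](O[Si](CC)(CC)CC)c1ccc(OC(=O)C(C)(C)C)c(OC)c1)C[N+](=O)[O-]
F3 | step 8 | ozonide of 12, 4-[(R)-(tert-butyldimethylsilyloxy)(1,2,4-trioxolan-3-yl)methyl]-2-methoxyphenyl pivalate | COc1cc([C@@H](O[Si](C)(C)C(C)(C)C)C2OCOO2)ccc1OC(=O)C(C)(C)C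
F4 | step 8 | 4-[(1R)-1-(tert-butyldimethylsilyloxy)-2-oxoethyl]-2-methoxyphenyl pivalate | COc1cc([C@@H](O[Si](C)(C)C(C)(C)C)C=O)ccc1OC(=O)C(C)(C)C
F5 | step 8 | 4-[(1R)-1-(tert-butyldimethylsilyloxy)-2-hydroxy-3-nitropropyl]-2-methoxyphenyl pivalate (epimers at C2) | COc1cc([C@@H](O[Si](C)(C)C(C)(C)C)C(O)C[N+](=O)[O-])ccc1OC(=O)C(C)(C)C
F6 | step 11 | (2R,3R)-2-[(R)-ArP(tert-butyldimethylsilyloxy)methyl]-3-[(S)-ArP(hydroxy)methyl]-4-nitrobutan-1-ol | OC[C@H]([C@@H](O[Si](C)(C)C(C)(C)C)c1ccc(OC(=O)C(C)(C)C)c(OC)c1)[C@@H]([C@H](O)c1ccc(OC(=O)C(C)(C)C)c(OC)c1)C[N+](=O)[O-]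
F7 | step 11 | primary 4-methylbenzenesulfonate of F6 | Cc1ccc(S(=O)(=O)OC[C@H]([C@@H](O[Si](C)(C)C(C)(C)C)c2ccc(OC(=O)C(C)(C)C)c(OC)c2)[C@@H]([C@H](O)c2ccc(OC(=O)C(C)(C)C)c(OC)c2)C[N+](=O)[O-])cc1
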